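**Plan**

Cuts: C15–C15′ (sp2–sp2 coupling of two C20 halves); C10=C11 and C8=C9 in each half (Wittig reactions with a C6 enyne unit and a C3 unit); in each ring C1–C2 and C5–C6.
Enabling feature: in both rings the CMe2 carbon C1 and the ylidene carbon C6 (=C7) are the distal C=C of a γ,γ-dimethylallene, and C2–C3(O)–C4–C5(CH3) is the diene of triacetic acid lactone. A pyrone–allene [4+2] cycloaddition, with the lactone bridge leaving as CO2, gives one achiral ylidene-enone 11 that serves ring A and ring B.
Forward: pyrone 2 + allenamide 8 → 11; ring A (3,5-diol) by epoxidation of C4=C5, reductive opening and directed reduction; ring B by CBS reduction; each C11 amide → enal → C14 dienal → C20 trienyne with one shared batch of C6 ylide; the halves are joined at C15–C15′; desilylation.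
Stereochemistry: C5 from catalyst-controlled epoxidation; C3 from C5 by intramolecular hydride delivery (1,3-anti); C3′ from CBS reduction; 6E and 6′E from approach of the pyrone anti to the amide group of the allene; chain olefins from stabilised ylides, I2 equilibration and syn hydrometalation.

Key step: step 4

Locants: ring A = C1 (CMe2), C2, C3 (CHOH), C4, C5 (C(CH3)OH), C6 (=C7); chain C7–C15; ring B (3′-hydroxy-4′,5′-ene ring) and its half chain carry primed locants.
Remark on the chemistry: the sense of induction in steps 5 and 15 is assigned by analogy with simpler cyclohexenones; should it prove opposite, the pseudoenantiomeric amine (from quinine) or (S)-CBS is taken. Compound 9 forms as a racemate (one enantiomer is drawn). Ylide 21 is made as one batch of cold THF solution and divided at once between steps 13 and 19, so aldehydes 18 and 28 are brought to that point together.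

Step 1
Reactants: 1 4-hydroxy-6-methyl-2H-pyran-2-one (triacetic acid lactone)
Product: 2 6-methyl-2-oxo-2H-pyran-4-yl acetate
Conditions: Ac2O (1.5 equiv), pyridine, 0 to 25 °C
Reagents that add atoms: acetic anhydride, CC(=O)OC(C)=O
Why: O-acylation of the acidic enol gives the enol acetate, which removes the acidic proton and keeps the C3 oxygen masked through the cycloaddition; no stereocenter.

Step 2
Reactants: 3 2-bromo-N-methoxy-N-methylacetamide
Product: 4 [2-(methoxy(methyl)amino)-2-oxoethyl]triphenylphosphonium bromide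
Conditions: PPh3 (1.0 equiv), PhMe, 50 °C
Reagents that add atoms: triphenylphosphine, c1ccc(cc1)P(c1ccccc1)c1ccccc1
Why: SN2 quaternisation of the phosphine by the α-bromo amide (phosphonium salt formation).

Step 3
Reactants: 4 [2-(methoxy(methyl)amino)-2-oxoethyl]triphenylphosphonium bromide; 5 2-methylpropanoyl chloride
Product: 8 N-methoxy-N,4-dimethylpenta-2,3-dienamide, via stabilised ylide 6 (not isolated), via dimethylketene 7 (not isolated)
Conditions: Et3N (2.2 equiv), CH2Cl2, 0 to 25 °C
Reagents that add atoms: none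
Why: Et3N forms ylide 6 from 4 and dimethylketene 7 from 5, and Wittig olefination of the ketene carbonyl gives the allene (Wittig reaction of a ketene); the allene carries no stereo element because C4 bears two methyl groups.

Step 4
Reactants: 2 6-methyl-2-oxo-2H-pyran-4-yl acetate; 8 N-methoxy-N,4-dimethylpenta-2,3-dienamide
Product: 11 (2E)-N-methoxy-N-methyl-2-(2,6,6-trimethyl-4-oxocyclohex-2-en-1-ylidene)acetamide, via bridged lactone 9 (not isolated), via dienyl acetate 10 (not isolated)
Conditions: 8 (1.5 equiv), BHT (5 mol %), PhMe, sealed tube, 140 °C; then K2CO3 (0.2 equiv), MeOH, 0 °C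
Reagents that add atoms: none
Why: Proposed new method: pyrone 2 is expected to add as the 4π partner across the distal Me2C=C π-bond of allene 8 in an asynchronous [4+2] cycloaddition in which the electrophilic C6 of the pyrone bonds to the central allene carbon and the CMe2 terminus, which takes up the positive charge, bonds to the nucleophilic pyrone C3; bridged lactone 9 then loses CO2 by retro-[4+2] to 10, and K2CO3/MeOH cleaves the enol acetate so that protonation at C2 gives enone 11. The closest known reaction type is the thermal cycloaddition/decarboxylation of 2-pyrones with alkenes and alkynes, which is not described for an acyclic allene. The carbocycle is closed in one suprafacial six-electron event (both σ-bonds in the same transition state, so no separate cyclisation mode applies), and the lactone bridge is only a temporary ring. The two bridgehead centres of 9 are fixed relative to each other by the bicycle, form as a racemate and are erased with the CO2, so 11 is achiral and no stereocenter has to be controlled here. What has to be controlled is site, orientation and olefin geometry: the Weinreb amide makes its own α,β-bond a poor partner and the two methyl groups make the distal bond the most electron-rich one, the orientation follows the polarisation just described (quaternary carbon next to the future C2, methyl-bearing carbon next to the ylidene carbon), and because the amide lies in the plane of the reacting π-orbitals the pyrone has to come in anti to it, which places C8 cis to CMe2, the (6E)-geometry of both rings.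

Step 5
Reactants: 11 (2E)-N-methoxy-N-methyl-2-(2,6,6-trimethyl-4-oxocyclohex-2-en-1-ylidene)acetamide
Product: 12 (2E)-N-methoxy-N-methyl-2-[(1R,6R)-1,3,3-trimethyl-5-oxo-7-oxabicyclo[4.1.0]heptan-2-ylidene]acetamide (C4–C5 epoxide)
Conditions: 9-amino-9-deoxy-epi-quinidine (10 mol %), CF3CO2H (20 mol %), 50 % aq. H2O2 (1.5 equiv), dioxane, 35 °C
Reagents that add atoms: hydrogen peroxide, OO
Why: Iminium-catalysed asymmetric Weitz–Scheffer epoxidation: the primary amine forms an iminium ion with the ring ketone, hydroperoxide adds to C5 on the face left open by the catalyst and the enamine closes the cis-epoxide, so C4 and C5 are set together under catalyst control, while C7 (α-carbon of the amide) is not a site for 1,6-attack.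

Step 6
Reactants: 12 (2E)-N-methoxy-N-methyl-2-[(1R,6R)-1,3,3-trimethyl-5-oxo-7-oxabicyclo[4.1.0]heptan-2-ylidene]acetamide
Product: 13 (2E)-2-[(2S)-2-hydroxy-2,6,6-trimethyl-4-oxocyclohexylidene]-N-methoxy-N-methylacetamide
Conditions: SmI2 (2.2 equiv), THF/MeOH 4:1, –90 °C
Reagents that add atoms: none
Why: SmI2 reduction of an α,β-epoxy ketone: the ketyl cleaves the Cα–O bond (C4–O) and MeOH protonates the enolate, so the C5–O bond and its configuration are kept (C5 becomes S by descriptor only).

Step 7
Reactants: 13 (2E)-2-[(2S)-2-hydroxy-2,6,6-trimethyl-4-oxocyclohexylidene]-N-methoxy-N-methylacetamide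
Product: 14 (2E)-2-[(2S,4R)-2,4-dihydroxy-2,6,6-trimethylcyclohexylidene]-N-methoxy-N-methylacetamide
Conditions: Me4NBH(OAc)3 (5 equiv), MeCN/AcOH 1:1, –30 °C
Reagents that add atoms: none
Why: Evans–Saksena reduction: the tertiary C5–OH exchanges an acetate on boron and delivers hydride intramolecularly to the face of the C3 ketone syn to itself, which should give the 1,3-anti (trans) diol, that is (3R) from (5S).

Step 8
Reactants: 14 (2E)-2-[(2S,4R)-2,4-dihydroxy-2,6,6-trimethylcyclohexylidene]-N-methoxy-N-methylacetamide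
Product: 15 (2E)-N-methoxy-N-methyl-2-[(2S,4R)-2,6,6-trimethyl-2,4-bis(triethylsilyloxy)cyclohexylidene]acetamide
Conditions: Et3SiOTf (2.6 equiv), 2,6-lutidine (4 equiv), CH2Cl2, –78 to 0 °C
Reagents that add atoms: triethylsilyl trifluoromethanesulfonate, CC[Si](CC)(CC)OS(=O)(=O)C(F)(F)F
Why: O-silylation of both hydroxyls (the silyl triflate is needed for the tertiary allylic alcohol) under buffered conditions that leave both carbinol centres untouched.

Step 9
Reactants: 15 (2E)-N-methoxy-N-methyl-2-[(2S,4R)-2,6,6-trimethyl-2,4-bis(triethylsilyloxy)cyclohexylidene]acetamide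
Product: 16 (2E)-2-[(2S,4R)-2,6,6-trimethyl-2,4-bis(triethylsilyloxy)cyclohexylidene]acetaldehyde
Conditions: i-Bu2AlH (1.3 equiv), THF, –78 °C; aq. potassium sodium tartrate
Reagents that add atoms: none
Why: Hydride reduction of a Weinreb amide stops at the chelated hemiaminal, which releases the aldehyde (C8) on work-up.

Step 10
Reactants: 16 (2E)-2-[(2S,4R)-2,6,6-trimethyl-2,4-bis(triethylsilyloxy)cyclohexylidene]acetaldehyde; 17 2-(triphenyl-λ5-phosphanylidene)propanal
Product: 18 (2E,4E)-2-methyl-4-[(2S,4R)-2,6,6-trimethyl-2,4-bis(triethylsilyloxy)cyclohexylidene]but-2-enal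
Conditions: PhMe, 90 °C
Reagents that add atoms: none
Why: Wittig reaction of the stabilised formyl ylide forms C8=C9 with the E-selectivity typical of stabilised ylides and stops at the less reactive α-methyl enal.

Step 11
Reactants: 19 (2E)-3-methylpent-2-en-4-yn-1-ol
Product: 20 [(2E)-3-methylpent-2-en-4-yn-1-yl]triphenylphosphonium bromide
Conditions: PPh3·HBr (1.0 equiv), CH2Cl2, 25 °C
Reagents that add atoms: triphenylphosphine hydrobromide, [Br-].c1ccc(cc1)[PH+](c1ccccc1)c1ccccc1
Why: Acid-promoted substitution of the primary allylic alcohol by the phosphine (allylic phosphonium salt formation), expected to keep the (E)-olefin.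

Step 12
Reactants: 20 [(2E)-3-methylpent-2-en-4-yn-1-yl]triphenylphosphonium bromide
Product: 21 [(2E)-3-methylpent-2-en-4-yn-1-ylidene]triphenyl-λ5-phosphane (enynyl ylide, kept as a cold THF solution)
Conditions: NaN(SiMe3)2 (0.98 equiv), THF, –78 °C, 30 min; the solution is divided at once between steps 13 and 19
Reagents that add atoms: none
Why: Ylide formation by deprotonation of the phosphonium α-CH2, which is more acidic than the acetylenic CH; the slight deficit of base leaves no amide base to attack the aldehydes, and one batch serves both halves.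

Step 13
Reactants: 18 (2E,4E)-2-methyl-4-[(2S,4R)-2,6,6-trimethyl-2,4-bis(triethylsilyloxy)cyclohexylidene]but-2-enal; 21 [(2E)-3-methylpent-2-en-4-yn-1-ylidene]triphenyl-λ5-phosphane
Product: 22 ring A trienyne: (2S,4R)-2,6,6-trimethyl-2,4-bis(triethylsilyloxy)cyclohexane bearing at C1 the (1E)-[(2E,4E,6E)-3,7-dimethylnona-2,4,6-trien-8-yn-1-ylidene] chain
Conditions: 21 (1.3 equiv, THF solution from step 12), THF, –78 to 0 °C; then I2 (0.5 mol %), hexane, 25 °C, diffuse light
Reagents that add atoms: none
Why: Wittig reaction of the semi-stabilised allylic ylide forms C10=C11, and the hindered (10Z) isomer is equilibrated to (10E) by iodine catalysis.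

Step 14
Reactants: 22 ring A trienyne
Product: 24 ring A tetraenyl iodide: the same ring bearing the (1E)-[(2E,4E,6E,8E)-9-iodo-3,7-dimethylnona-2,4,6,8-tetraen-1-ylidene] chain, via alkenylzirconocene 23 (not isolated)
Conditions: Cp2Zr(H)Cl (1.3 equiv), THF, 25 °C, dark; then I2 (1.1 equiv), THF, –78 to 0 °C
Reagents that add atoms: iodine, II
Why: Hydrozirconation adds Zr–H syn across the terminal alkyne with zirconium at C15, and iodinolysis with retention gives the (14E)-alkenyl iodide.

Step 15
Reactants: 11 (2E)-N-methoxy-N-methyl-2-(2,6,6-trimethyl-4-oxocyclohex-2-en-1-ylidene)acetamide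
Product: 25 (2E)-2-[(4S)-4-hydroxy-2,6,6-trimethylcyclohex-2-en-1-ylidene]-N-methoxy-N-methylacetamide
Conditions: (R)-2-methyl-CBS-oxazaborolidine (20 mol %), catecholborane (1.5 equiv), PhMe, –78 °C
Reagents that add atoms: none
Why: CBS reduction: the ketone binds the catalyst boron anti to its larger alkenyl substituent and hydride is delivered to one face (1,2-reduction), which sets C3′ as (S).

Step 16
Reactants: 25 (2E)-2-[(4S)-4-hydroxy-2,6,6-trimethylcyclohex-2-en-1-ylidene]-N-methoxy-N-methylacetamide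
Product: 26 (2E)-2-[(4S)-4-(tert-butyldimethylsilyloxy)-2,6,6-trimethylcyclohex-2-en-1-ylidene]-N-methoxy-N-methylacetamide
Conditions: t-BuMe2SiCl (1.3 equiv), imidazole, DMF, 25 °C
Reagents that add atoms: tert-butyldimethylsilyl chloride, CC(C)(C)[Si](C)(C)Cl
Why: Silyl protection of the ionisation-prone secondary allylic alcohol without change at C3′.

Step 17
Reactants: 26 (2E)-2-[(4S)-4-(tert-butyldimethylsilyloxy)-2,6,6-trimethylcyclohex-2-en-1-ylidene]-N-methoxy-N-methylacetamide
Product: 27 (2E)-2-[(4S)-4-(tert-butyldimethylsilyloxy)-2,6,6-trimethylcyclohex-2-en-1-ylidene]acetaldehyde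
Conditions: i-Bu2AlH (1.3 equiv), THF, –78 °C; aq. potassium sodium tartrate
Reagents that add atoms: none
Why: Weinreb amide reduction to the aldehyde (C8′), as in step 9.

Step 18
Reactants: 27 (2E)-2-[(4S)-4-(tert-butyldimethylsilyloxy)-2,6,6-trimethylcyclohex-2-en-1-ylidene]acetaldehyde; 17 2-(triphenyl-λ5-phosphanylidene)propanal
Product: 28 (2E,4E)-4-[(4S)-4-(tert-butyldimethylsilyloxy)-2,6,6-trimethylcyclohex-2-en-1-ylidene]-2-methylbut-2-enal
Conditions: PhMe, 90 °C
Reagents that add atoms: none
Why: Wittig reaction of the stabilised ylide forms C8′=C9′ with E-selectivity, as in step 10.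

Step 19
Reactants: 28 (2E,4E)-4-[(4S)-4-(tert-butyldimethylsilyloxy)-2,6,6-trimethylcyclohex-2-en-1-ylidene]-2-methylbut-2-enal; 21 [(2E)-3-methylpent-2-en-4-yn-1-ylidene]triphenyl-λ5-phosphane
Product: 29 ring B trienyne: (4S)-4-(tert-butyldimethylsilyloxy)-2,6,6-trimethylcyclohex-2-ene bearing at C1 the (1E)-[(2E,4E,6E)-3,7-dimethylnona-2,4,6-trien-8-yn-1-ylidene] chain
Conditions: 21 (1.3 equiv, THF solution from step 12), THF, –78 to 0 °C; then I2 (0.5 mol %), hexane, 25 °C, diffuse light
Reagents that add atoms: none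
Why: Wittig reaction of the allylic ylide forms C10′=C11′ and iodine equilibration gives the (10′E) isomer, as in step 13.

Step 20
Reactants: 29 ring B trienyne; 24 ring A tetraenyl iodide
Product: 31 3,5-bis-O-triethylsilyl-3′-O-tert-butyldimethylsilyl ether of the target, via alkenylboronate 30 (not isolated)
Conditions: pinacolborane (1.2 equiv), Cp2Zr(H)Cl (10 mol %), Et3N (10 mol %), CH2Cl2, 25 °C; then 24, Pd(PPh3)4 (5 mol %), TlOEt (1.5 equiv), THF/H2O 3:1, 25 °C, dark
Reagents that add atoms: none
Why: Zirconium-catalysed syn hydroboration of the terminal alkyne gives the (14′E)-alkenylboronate, and Suzuki–Miyaura coupling with the alkenyl iodide forms the C15–C15′ single bond with retention at both partners.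

Step 21
Reactants: 31 3,5-bis-O-triethylsilyl-3′-O-tert-butyldimethylsilyl ether of the target
Product: 32 target triol (CNP0269135.1)
Conditions: Bu4NF (4 equiv), AcOH (4 equiv), THF, 0 to 25 °C, dark
Reagents that add atoms: none
Why: Buffered fluoride cleavage of the three silyl ethers avoids acid, which would ionise the tertiary and secondary allylic alcohols, and leaves the polyene and all three stereocenters untouched.

**Compound list**

1 | 4-hydroxy-6-methyl-2H-pyran-2-one (triacetic acid lactone) | CC1=CC(O)=CC(=O)O1 | starting material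
2 | 6-methyl-2-oxo-2H-pyran-4-yl acetate | CC(=O)OC1=CC(=O)OC(C)=C1 | intermediate
3 | 2-bromo-N-methoxy-N-methylacetamide | CON(C)C(=O)CBr | starting material
4 | [2-(methoxy(methyl)amino)-2-oxoethyl]triphenylphosphonium bromide | CON(C)C(=O)C[P+](c1ccccc1)(c1ccccc1)c1ccccc1.[Br-] | intermediate
5 | 2-methylpropanoyl chloride | CC(C)C(Cl)=O | starting material
6 | N-methoxy-N-methyl-2-(triphenyl-λ5-phosphanylidene)acetamide | CON(C)C(=O)C=P(c1ccccc1)(c1ccccc1)c1ccccc1 | intermediate
7 | 2-methylprop-1-en-1-one (dimethylketene) | CC(C)=C=O | intermediate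
8 | N-methoxy-N,4-dimethylpenta-2,3-dienamide | CC(C)=C=CC(=O)N(C)OC | intermediate
9 | (7E)-7-[2-(methoxy(methyl)amino)-2-oxoethylidene]-1,8,8-trimethyl-3-oxo-2-oxabicyclo[2.2.2]oct-5-en-5-yl acetate, racemic | CC(=O)OC1=C[C@@]2(C)OC(=O)[C@@H]1C(C)(C)/C2=C\C(=O)N(C)OC | intermediate
10 | (4Z)-4-[2-(methoxy(methyl)amino)-2-oxoethylidene]-3,3,5-trimethylcyclohexa-1,5-dien-1-yl acetate | CON(C)C(=O)/C=C1\C(C)(C)C=C(OC(C)=O)C=C1C | intermediate
11 | (2E)-N-methoxy-N-methyl-2-(2,6,6-trimethyl-4-oxocyclohex-2-en-1-ylidene)acetamide | CON(C)C(=O)/C=C1\C(C)(C)CC(=O)C=C1C | intermediate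
12 | (2E)-N-methoxy-N-methyl-2-[(1R,6R)-1,3,3-trimethyl-5-oxo-7-oxabicyclo[4.1.0]heptan-2-ylidene]acetamide | CON(C)C(=O)/C=C1\C(C)(C)CC(=O)[C@@H]2O[C@]12C | intermediate
13 | (2E)-2-[(2S)-2-hydroxy-2,6,6-trimethyl-4-oxocyclohexylidene]-N-methoxy-N-methylacetamide | CON(C)C(=O)/C=C1\C(C)(C)CC(=O)C[C@]1(C)O | intermediate
14 | (2E)-2-[(2S,4R)-2,4-dihydroxy-2,6,6-trimethylcyclohexylidene]-N-methoxy-N-methylacetamide | CON(C)C(=O)/C=C1\C(C)(C)C[C@@H](O)C[C@]1(C)O | intermediate
15 | (2E)-N-methoxy-N-methyl-2-[(2S,4R)-2,6,6-trimethyl-2,4-bis(triethylsilyloxy)cyclohexylidene]acetamide | CON(C)C(=O)/C=C1\C(C)(C)C[C@@H](O[Si](CC)(CC)CC)C[C@]1(C)O[Si](CC)(CC)CC | intermediate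
16 | (2E)-2-[(2S,4R)-2,6,6-trimethyl-2,4-bis(triethylsilyloxy)cyclohexylidene]acetaldehyde | O=C/C=C1\C(C)(C)C[C@@H](O[Si](CC)(CC)CC)C[C@]1(C)O[Si](CC)(CC)CC | intermediate
17 | 2-(triphenyl-λ5-phosphanylidene)propanal | CC(C=O)=P(c1ccccc1)(c1ccccc1)c1ccccc1 | starting material
18 | (2E,4E)-2-methyl-4-[(2S,4R)-2,6,6-trimethyl-2,4-bis(triethylsilyloxy)cyclohexylidene]but-2-enal | O=C/C(C)=C/C=C1\C(C)(C)C[C@@H](O[Si](CC)(CC)CC)C[C@]1(C)O[Si](CC)(CC)CC | intermediate
19 | (2E)-3-methylpent-2-en-4-yn-1-ol | OC/C=C(C)/C#C | starting material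
20 | [(2E)-3-methylpent-2-en-4-yn-1-yl]triphenylphosphonium bromide | C#C/C(C)=C/C[P+](c1ccccc1)(c1ccccc1)c1ccccc1.[Br-] | intermediate
21 | [(2E)-3-methylpent-2-en-4-yn-1-ylidene]triphenyl-λ5-phosphane | C#C/C(C)=C/C=P(c1ccccc1)(c1ccccc1)c1ccccc1 | intermediate
22 | ring A trienyne: (2S,4R)-1-[(1E)-(2E,4E,6E)-3,7-dimethylnona-2,4,6-trien-8-yn-1-ylidene]-2,6,6-trimethyl-2,4-bis(triethylsilyloxy)cyclohexane | C#C/C(C)=C/C=C/C(C)=C/C=C1\C(C)(C)C[C@@H](O[Si](CC)(CC)CC)C[C@]1(C)O[Si](CC)(CC)CC | intermediate
23 | chlorobis(cyclopentadienyl)[(1E)-alkenyl]zirconium from 22 (Zr at C15; cyclopentadienyl rings drawn η1) | Cl[Zr](/C=C/C(C)=C/C=C/C(C)=C/C=C1\C(C)(C)C[C@@H](O[Si](CC)(CC)CC)C[C@]1(C)O[Si](CC)(CC)CC)(C2C=CC=C2)C3C=CC=C3 | intermediate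
24 | ring A tetraenyl iodide: (2S,4R)-1-[(1E)-(2E,4E,6E,8E)-9-iodo-3,7-dimethylnona-2,4,6,8-tetraen-1-ylidene]-2,6,6-trimethyl-2,4-bis(triethylsilyloxy)cyclohexane | I/C=C/C(C)=C/C=C/C(C)=C/C=C1\C(C)(C)C[C@@H](O[Si](CC)(CC)CC)C[C@]1(C)O[Si](CC)(CC)CC | intermediate
25 | (2E)-2-[(4S)-4-hydroxy-2,6,6-trimethylcyclohex-2-en-1-ylidene]-N-methoxy-N-methylacetamide | CC1=C[C@@H](O)CC(C)(C)\C1=C/C(=O)N(C)OC | intermediate
26 | (2E)-2-[(4S)-4-(tert-butyldimethylsilyloxy)-2,6,6-trimethylcyclohex-2-en-1-ylidene]-N-methoxy-N-methylacetamide | CC1=C[C@@H](O[Si](C)(C)C(C)(C)C)CC(C)(C)\C1=C/C(=O)N(C)OC | intermediate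
27 | (2E)-2-[(4S)-4-(tert-butyldimethylsilyloxy)-2,6,6-trimethylcyclohex-2-en-1-ylidene]acetaldehyde | CC1=C[C@@H](O[Si](C)(C)C(C)(C)C)CC(C)(C)\C1=C/C=O | intermediate
28 | (2E,4E)-4-[(4S)-4-(tert-butyldimethylsilyloxy)-2,6,6-trimethylcyclohex-2-en-1-ylidene]-2-methylbut-2-enal | CC1=C[C@@H](O[Si](C)(C)C(C)(C)C)CC(C)(C)\C1=C/C=C(C)/C=O | intermediate
29 | ring B trienyne: (4S)-4-(tert-butyldimethylsilyloxy)-1-[(1E)-(2E,4E,6E)-3,7-dimethylnona-2,4,6-trien-8-yn-1-ylidene]-2,6,6-trimethylcyclohex-2-ene | CC1=C[C@@H](O[Si](C)(C)C(C)(C)C)CC(C)(C)\C1=C/C=C(C)/C=C/C=C(C)/C#C | intermediate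
30 | ring B (14′E)-alkenyl pinacolboronate from 29 (boron at C15′) | CC1=C[C@@H](O[Si](C)(C)C(C)(C)C)CC(C)(C)\C1=C/C=C(C)/C=C/C=C(C)/C=C/B2OC(C)(C)C(C)(C)O2 | intermediate
31 | 3,5-bis-O-triethylsilyl-3′-O-tert-butyldimethylsilyl ether of the target | CC1=C[C@@H](O[Si](C)(C)C(C)(C)C)CC(C)(C)\C1=C/C=C(C)/C=C/C=C(C)/C=C/C=C/C(C)=C/C=C/C(C)=C/C=C1\C(C)(C)C[C@@H](O[Si](CC)(CC)CC)C[C@]1(C)O[Si](CC)(CC)CC | intermediate
32 | target CNP0269135.1: all-E retro-carotenoid triol, ring A (3R,5S)-3,5-dihydroxy (cyclohexylidene), ring B (3′S)-3′-hydroxy-4′,5′-ene (cyclohexenylidene) | CC1=C[C@@H](O)CC(C)(C)\C1=C/C=C(C)/C=C/C=C(C)/C=C/C=C/C(C)=C/C=C/C(C)=C/C=C1\C(C)(C)C[C@@H](O)C[C@]1(C)O | target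

Total step count: 21. Longest linear sequence: 13 steps (steps 2, 3, 4, 5, 6, 7, 8, 9, 10, 13, 14, 20, 21).

**Steps most likely to fail**

Step 4 (proposed new method). The pyrone may add to the amide-conjugated double bond of the allene instead of the distal one, or the allene may be consumed thermally (dimerisation, ene reactions, a second cycloaddition onto diene 10) before the pyrone reacts. The fallback sets out from bromoacetamide 3 and returns to the route at 11, using only known carbonyl chemistry. Commercial 2,6,6-trimethylcyclohex-2-ene-1,4-dione is converted at its less hindered carbonyl into the monoketal 7,9,9-trimethyl-1,4-dioxaspiro[4.5]dec-6-en-8-one F1 (ethylene glycol, p-TsOH, PhH, water separator). The zinc enolate of 3 (Zn, THF, reflux; Reformatsky reaction) adds to the remaining hindered ketone to give the tertiary alcohol 2-(8-hydroxy-7,9,9-trimethyl-1,4-dioxaspiro[4.5]dec-6-en-8-yl)-N-methoxy-N-methylacetamide F2. Aqueous HCl in THF then dehydrates F2 (only the exocyclic direction carries a hydrogen) and removes the ketal, giving 11; a trace of I2 would equilibrate the exocyclic olefin to the E-isomer.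

Step 5. Iminium formation with the β,β-disubstituted, cross-conjugated enone may be slow, or the facial selectivity may be poor. The fallback sets out from allylic alcohol 25 (step 15) and returns at 12, so that the CBS-set carbinol controls the epoxide. Hydroxyl-directed epoxidation of the C4=C5 bond (VO(acac)2 cat., t-BuOOH, PhH, 25 °C) gives the syn epoxy alcohol (2E)-2-[(1R,5S,6S)-5-hydroxy-1,3,3-trimethyl-7-oxabicyclo[4.1.0]heptan-2-ylidene]-N-methoxy-N-methylacetamide F3. Dess–Martin oxidation of the carbinol (NaHCO3, CH2Cl2) then gives epoxy ketone 12 with the epoxide on the required face.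

Step 20. Protodeboronation or homocoupling of the polyenylboronate, and degradation of both polyenes in the basic aqueous medium, may erode the coupling. The fallback sets out from alkyne 29 and iodide 24 and returns at 31. Sonogashira coupling (Pd(PPh3)4, CuI, Et3N, THF, 25 °C) gives the 14′,15′-didehydro compound F4. Semi-reduction of the triple bond with zinc activated by Cu(OAc)2 and AgNO3 in aqueous MeOH gives the (14′Z)-isomer F5. Iodine-catalysed equilibration (I2, hexane, diffuse light) of the hindered cis bond then gives all-E 31.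

**Further compounds**

F1 | step 4 | 7,9,9-trimethyl-1,4-dioxaspiro[4.5]dec-6-en-8-one | CC1=CC2(CC(C)(C)C1=O)OCCO2
F2 | step 4 | 2-(8-hydroxy-7,9,9-trimethyl-1,4-dioxaspiro[4.5]dec-6-en-8-yl)-N-methoxy-N-methylacetamide, racemic | CC1=CC2(CC(C)(C)C1(O)CC(=O)N(C)OC)OCCO2
F3 | step 5 | (2E)-2-[(1R,5S,6S)-5-hydroxy-1,3,3-trimethyl-7-oxabicyclo[4.1.0]heptan-2-ylidene]-N-methoxy-N-methylacetamide | CON(C)C(=O)/C=C1\C(C)(C)C[C@H](O)[C@@H]2O[C@]12C
F4 | step 20 | 14′,15′-didehydro derivative of 31 | CC1=C[C@@H](O[Si](C)(C)C(C)(C)C)CC(C)(C)\C1=C/C=C(C)/C=C/C=C(C)/C#C/C=C/C(C)=C/C=C/C(C)=C/C=C1\C(C)(C)C[C@@H](O[Si](CC)(CC)CC)C[C@]1(C)O[Si](CC)(CC)CC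
F5 | step 20 | (14′Z)-isomer of 31 | CC1=C[C@@H](O[Si](C)(C)C(C)(C)C)CC(C)(C)\C1=C/C=C(C)/C=C/C=C(C)/C=C\C=C\C(C)=C\C=C\C(C)=C\C=C1/C(C)(C)C[C@@H](O[Si](CC)(CC)CC)C[C@]1(C)O[Si](CC)(CC)CC
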